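The central ring E is built, not made by coupling two arenes: its C2'–C3' and C1'–C6' bonds are cut. The feature exploited is that O4' of ring E lies para to C1' (the carbon bonded to chromone carbon C2'') and ortho to C3' (the carbon bonded to C8 of ring A), the pattern that a 2-oxygenated diene and an acceptor alkyne deliver. One cycloaddition–dehydrogenation thus forms ring E, unites both flavone halves and fixes the C8–C3' linkage. Its precursors are a benzyl-protected flavone carrying a (Z)-2-silyloxybuta-1,3-dienyl chain at C8 and 5,7-bis(benzyloxy)-2-ethynylchromone, both made from one dibenzylated phloroacetophenone.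

Key step: step 11

Assumption: the target SMILES defines no configuration for the C8–C3' biaryl axis, so the axis is treated as freely rotating and no stereochemical element has to be controlled.

Step 1
Reactants: 1 2,4,6-trihydroxyacetophenone
Product: 2 1-[2,4-bis(benzyloxy)-6-hydroxyphenyl]ethan-1-one
Conditions: BnBr (2.05 equiv), K2CO3, DMF, 0 °C to rt
Reagents that add atoms: benzyl bromide, BrCc1ccccc1
Why: Williamson etherification takes the para hydroxyl and one of the two equivalent ortho hydroxyls, while the remaining ortho hydroxyl is held back by its hydrogen bond to the ketone, so two equivalents of halide should stop at the dibenzyl ether.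

Step 2
Reactants: 2 1-[2,4-bis(benzyloxy)-6-hydroxyphenyl]ethan-1-one; 3 allyl bromide
Product: 4 1-[2-(allyloxy)-4,6-bis(benzyloxy)phenyl]ethan-1-one
Conditions: K2CO3, DMF, 60 °C
Reagents that add atoms: none
Why: Williamson etherification of the chelated phenol, which is slow with benzyl bromide at room temperature but should proceed with the reactive allylic halide in warm DMF.

Step 3
Reactants: 4 1-[2-(allyloxy)-4,6-bis(benzyloxy)phenyl]ethan-1-one
Product: 5 1-[3-allyl-4,6-bis(benzyloxy)-2-hydroxyphenyl]ethan-1-one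
Conditions: PhNEt2, 195 °C, Ar
Reagents that add atoms: none
Why: Aromatic Claisen rearrangement ([3,3]-sigmatropic shift, then tautomerisation) can deliver the allyl group only to C3, the single free ortho position of the ether oxygen, which places the chain on the carbon that becomes C8 of the flavone.

Step 4
Reactants: 5 1-[3-allyl-4,6-bis(benzyloxy)-2-hydroxyphenyl]ethan-1-one; 6 4-(benzyloxy)-3-methoxybenzoic acid
Product: 9 8-allyl-5,7-bis(benzyloxy)-2-[4-(benzyloxy)-3-methoxyphenyl]-4H-chromen-4-one, via acid chloride 7 (not isolated), via diketone 8 (not isolated)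
Conditions: 6, (COCl)2, DMF (cat.), CH2Cl2, rt; 5, LiN(SiMe3)2 (3.2 equiv), THF, −78 °C, then 7, −78 °C to rt; aq. HCl; TsOH·H2O (cat.), toluene, 90 °C
Reagents that add atoms: none
Why: C-acylation of the lithium phenoxide–enolate dianion by the aroyl chloride (a Claisen-type condensation; any O-aroyl ester converges by Baker–Venkataraman acyl shift) gives the 1,3-diketone, and acid-catalysed cyclodehydration through the only free phenol closes the pyranone with the allyl group at C8.

Step 5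
Reactants: 9 8-allyl-5,7-bis(benzyloxy)-2-[4-(benzyloxy)-3-methoxyphenyl]-4H-chromen-4-one
Product: 10 2-{5,7-bis(benzyloxy)-2-[4-(benzyloxy)-3-methoxyphenyl]-4-oxo-4H-chromen-8-yl}acetaldehyde
Conditions: OsO4 (cat.), NaIO4, 2,6-lutidine, dioxane/H2O (3:1), rt
Reagents that add atoms: osmium tetroxide, O=[Os](=O)(=O)=O (its oxygen, replenished by sodium periodate, [Na+].[O-]I(=O)(=O)=O, becomes the aldehyde oxygen)
Why: Lemieux–Johnson oxidation, in which OsO4 dihydroxylates the isolated terminal alkene far faster than the electron-poor, trisubstituted C2=C3 bond of the flavone and periodate cleaves the diol, with 2,6-lutidine holding back over-oxidation.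

Step 6
Reactants: 10 2-{5,7-bis(benzyloxy)-2-[4-(benzyloxy)-3-methoxyphenyl]-4-oxo-4H-chromen-8-yl}acetaldehyde; 11 vinylmagnesium bromide
Product: 12 racemic 5,7-bis(benzyloxy)-2-[4-(benzyloxy)-3-methoxyphenyl]-8-(2-hydroxybut-3-en-1-yl)-4H-chromen-4-one
Conditions: CeCl3 (anhydrous), THF, −78 °C; aq. NH4Cl
Reagents that add atoms: none
Why: Grignard 1,2-addition through the less basic organocerium reagent should favour addition over enolisation of the arylacetaldehyde and leave the much less electrophilic chromone carbonyl alone at −78 °C; the carbinol stereocentre forms without control as a racemate and is removed in step 7.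

Step 7
Reactants: 12 racemic 5,7-bis(benzyloxy)-2-[4-(benzyloxy)-3-methoxyphenyl]-8-(2-hydroxybut-3-en-1-yl)-4H-chromen-4-one
Product: 13 5,7-bis(benzyloxy)-2-[4-(benzyloxy)-3-methoxyphenyl]-8-(2-oxobut-3-en-1-yl)-4H-chromen-4-one
Conditions: Dess–Martin periodinane, pyridine, CH2Cl2, 0 °C
Reagents that add atoms: none
Why: Dess–Martin oxidation of the secondary allylic alcohol runs near neutrality and without nucleophiles, so the polymerisation-prone arylmethyl vinyl ketone should form cleanly and is used at once.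

Step 8
Reactants: 13 5,7-bis(benzyloxy)-2-[4-(benzyloxy)-3-methoxyphenyl]-8-(2-oxobut-3-en-1-yl)-4H-chromen-4-one
Product: 14 5,7-bis(benzyloxy)-2-[4-(benzyloxy)-3-methoxyphenyl]-8-[(1Z)-2-(tert-butyldimethylsilyloxy)buta-1,3-dien-1-yl]-4H-chromen-4-one
Conditions: TBSOTf, Et3N, CH2Cl2, −78 to 0 °C
Reagents that add atoms: tert-butyldimethylsilyl trifluoromethanesulfonate, CC(C)(C)[Si](C)(C)OS(=O)(=O)C(F)(F)F
Why: Soft enolisation (silyl triflate and amine) can only occur towards the acidic benzylic CH2, giving the 2-silyloxydiene, and the (Z)-enol ether should prevail because the bulky di-ortho-substituted aryl group avoids the vinyl group and sits cis to the silyloxy oxygen.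

Step 9
Reactants: 2 1-[2,4-bis(benzyloxy)-6-hydroxyphenyl]ethan-1-one; 15 ethyl diethoxyacetate
Product: 18 5,7-bis(benzyloxy)-4-oxo-4H-chromene-2-carbaldehyde, via diketone 16 (not isolated), via diethyl acetal 17 (not isolated)
Conditions: NaH, THF, 0 °C to reflux; then AcOH, aq. H2SO4, 60 °C
Reagents that add atoms: water, O
Why: Crossed Claisen condensation of the ketone enolate with the acetal-protected glyoxylate ester gives the 1,3-diketone, and aqueous acid first cyclodehydrates it through the free phenol to the chromone and then hydrolyses the acetal to the aldehyde.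

Step 10
Reactants: 18 5,7-bis(benzyloxy)-4-oxo-4H-chromene-2-carbaldehyde; 19 dimethyl (1-diazo-2-oxopropyl)phosphonate
Product: 20 5,7-bis(benzyloxy)-2-ethynyl-4H-chromen-4-one
Conditions: K2CO3, MeOH/THF, 0 °C to rt
Reagents that add atoms: none
Why: Seyferth–Gilbert homologation in its Ohira–Bestmann form, in which methanolysis of the acetyl group frees the diazomethylphosphonate anion that adds to the non-enolisable, highly electrophilic aldehyde, and loss of dimethyl phosphate and N2 with a 1,2-hydrogen shift gives the terminal alkyne.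

Step 11
Reactants: 14 5,7-bis(benzyloxy)-2-[4-(benzyloxy)-3-methoxyphenyl]-8-[(1Z)-2-(tert-butyldimethylsilyloxy)buta-1,3-dien-1-yl]-4H-chromen-4-one; 20 5,7-bis(benzyloxy)-2-ethynyl-4H-chromen-4-one
Product: 22 5,7-bis(benzyloxy)-8-{5-[5,7-bis(benzyloxy)-4-oxo-4H-chromen-2-yl]-2-[(tert-butyldimethylsilyl)oxy]phenyl}-2-[4-(benzyloxy)-3-methoxyphenyl]-4H-chromen-4-one, via cyclohexadiene adduct 21 (not isolated)
Conditions: 14 (1.3 equiv), toluene, BHT (cat.), 120 °C, sealed tube; then DDQ (1.2 equiv), rt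
Reagents that add atoms: none
Why: A concerted but asynchronous [4+2] cycloaddition between the HOMO of the 2-silyloxydiene and the LUMO of the alkyne, whose terminal carbon is the vinylogous acceptor position of the chromone enone, forms C2'–C3' ahead of C1'–C6' and gives the 1,4-cyclohexadiene 21, from which DDQ abstracts the doubly allylic hydride at C3' before loss of a C6' proton aromatises the ring to the aryl silyl ether. The closest known chemistry is the Diels–Alder reaction of 2-silyloxybuta-1,3-dienes with ynones or propiolates followed by dehydrogenation to para-acyl aryl silyl ethers. Ring E is closed as a six-membered carbocycle by intermolecular suprafacial [4+2] addition across the two diene termini. The only new stereocentre, C3' of 21, forms as a racemate and is erased on aromatisation, so nothing has to be controlled. The step needs regioselectivity (C3' to the terminal alkyne carbon), which is secured by the silyloxy group at C4' placing the largest HOMO coefficient on the ring A-bearing terminus, by the twist of ring A (flanked by the C7 benzyloxy group and O1) that weakens its opposing aryl directing effect, and by sterics, since the hindered terminus meets the unsubstituted alkyne carbon. The (Z)-enol ether keeps ring A outside the s-cis diene so the cisoid conformer is reachable, and the neutral thermal conditions should leave both pyranone rings and all benzyl ethers intact.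

Step 12
Reactants: 22 5,7-bis(benzyloxy)-8-{5-[5,7-bis(benzyloxy)-4-oxo-4H-chromen-2-yl]-2-[(tert-butyldimethylsilyl)oxy]phenyl}-2-[4-(benzyloxy)-3-methoxyphenyl]-4H-chromen-4-one
Product: 23 5,7-bis(benzyloxy)-8-{5-[5,7-bis(benzyloxy)-4-oxo-4H-chromen-2-yl]-2-hydroxyphenyl}-2-[4-(benzyloxy)-3-methoxyphenyl]-4H-chromen-4-one
Conditions: TBAF, AcOH, THF, 0 °C
Reagents that add atoms: none
Why: Fluoride-induced desilylation of the aryl silyl ether is driven by the strong Si–F bond, and the acetic acid buffer protonates the phenoxide so that the base-sensitive pyranone rings and the benzyl ethers should be untouched.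

Step 13
Reactants: 23 5,7-bis(benzyloxy)-8-{5-[5,7-bis(benzyloxy)-4-oxo-4H-chromen-2-yl]-2-hydroxyphenyl}-2-[4-(benzyloxy)-3-methoxyphenyl]-4H-chromen-4-one
Product: 24 8-[5-(5,7-dihydroxy-4-oxo-4H-chromen-2-yl)-2-hydroxyphenyl]-5,7-dihydroxy-2-(4-hydroxy-3-methoxyphenyl)-4H-chromen-4-one
Conditions: H2 (1 atm), 10% Pd/C, THF/MeOH, rt
Reagents that add atoms: none
Why: Catalytic hydrogenolysis cleaves the five aryl benzyl ethers much faster than it reduces the aryl-conjugated C2=C3 bonds of the two chromones, so stopping after the uptake of five equivalents of hydrogen should give the hexaphenol with its methyl ether intact.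

Compound list
1 | 2,4,6-trihydroxyacetophenone | CC(=O)c1c(O)cc(O)cc1O | starting material
2 | 1-[2,4-bis(benzyloxy)-6-hydroxyphenyl]ethan-1-one | CC(=O)c1c(O)cc(OCc2ccccc2)cc1OCc1ccccc1 | intermediate
3 | allyl bromide | C=CCBr | starting material
4 | 1-[2-(allyloxy)-4,6-bis(benzyloxy)phenyl]ethan-1-one | CC(=O)c1c(OCC=C)cc(OCc2ccccc2)cc1OCc1ccccc1 | intermediate
5 | 1-[3-allyl-4,6-bis(benzyloxy)-2-hydroxyphenyl]ethan-1-one | CC(=O)c1c(O)c(CC=C)c(OCc2ccccc2)cc1OCc1ccccc1 | intermediate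
6 | 4-(benzyloxy)-3-methoxybenzoic acid | COc1cc(C(=O)O)ccc1OCc1ccccc1 | starting material
7 | 4-(benzyloxy)-3-methoxybenzoyl chloride | COc1cc(C(=O)Cl)ccc1OCc1ccccc1 | intermediate
8 | 1-[3-allyl-4,6-bis(benzyloxy)-2-hydroxyphenyl]-3-[4-(benzyloxy)-3-methoxyphenyl]propane-1,3-dione | COc1cc(C(=O)CC(=O)c2c(O)c(CC=C)c(OCc3ccccc3)cc2OCc2ccccc2)ccc1OCc1ccccc1 | intermediate
9 | 8-allyl-5,7-bis(benzyloxy)-2-[4-(benzyloxy)-3-methoxyphenyl]-4H-chromen-4-one | COc1cc(-c2cc(=O)c3c(OCc4ccccc4)cc(OCc4ccccc4)c(CC=C)c3o2)ccc1OCc1ccccc1 | intermediate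
10 | 2-{5,7-bis(benzyloxy)-2-[4-(benzyloxy)-3-methoxyphenyl]-4-oxo-4H-chromen-8-yl}acetaldehyde | COc1cc(-c2cc(=O)c3c(OCc4ccccc4)cc(OCc4ccccc4)c(CC=O)c3o2)ccc1OCc1ccccc1 | intermediate
11 | vinylmagnesium bromide | C=C[Mg]Br | starting material
12 | racemic 5,7-bis(benzyloxy)-2-[4-(benzyloxy)-3-methoxyphenyl]-8-(2-hydroxybut-3-en-1-yl)-4H-chromen-4-one | COc1cc(-c2cc(=O)c3c(OCc4ccccc4)cc(OCc4ccccc4)c(CC(O)C=C)c3o2)ccc1OCc1ccccc1 | intermediate
13 | 5,7-bis(benzyloxy)-2-[4-(benzyloxy)-3-methoxyphenyl]-8-(2-oxobut-3-en-1-yl)-4H-chromen-4-one | COc1cc(-c2cc(=O)c3c(OCc4ccccc4)cc(OCc4ccccc4)c(CC(=O)C=C)c3o2)ccc1OCc1ccccc1 | intermediate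
14 | 5,7-bis(benzyloxy)-2-[4-(benzyloxy)-3-methoxyphenyl]-8-[(1Z)-2-(tert-butyldimethylsilyloxy)buta-1,3-dien-1-yl]-4H-chromen-4-one | COc1cc(-c2cc(=O)c3c(OCc4ccccc4)cc(OCc4ccccc4)c(/C=C(\O[Si](C)(C)C(C)(C)C)C=C)c3o2)ccc1OCc1ccccc1 | intermediate
15 | ethyl diethoxyacetate | CCOC(OCC)C(=O)OCC | starting material
16 | 1-[2,4-bis(benzyloxy)-6-hydroxyphenyl]-4,4-diethoxybutane-1,3-dione | CCOC(OCC)C(=O)CC(=O)c1c(O)cc(OCc2ccccc2)cc1OCc1ccccc1 | intermediate
17 | 5,7-bis(benzyloxy)-2-(diethoxymethyl)-4H-chromen-4-one | CCOC(OCC)c1cc(=O)c2c(OCc3ccccc3)cc(OCc3ccccc3)cc2o1 | intermediate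
18 | 5,7-bis(benzyloxy)-4-oxo-4H-chromene-2-carbaldehyde | O=Cc1cc(=O)c2c(OCc3ccccc3)cc(OCc3ccccc3)cc2o1 | intermediate
19 | dimethyl (1-diazo-2-oxopropyl)phosphonate | COP(=O)(OC)C(=[N+]=[N-])C(C)=O | starting material
20 | 5,7-bis(benzyloxy)-2-ethynyl-4H-chromen-4-one | C#Cc1cc(=O)c2c(OCc3ccccc3)cc(OCc3ccccc3)cc2o1 | intermediate
21 | racemic 5,7-bis(benzyloxy)-8-{3-[5,7-bis(benzyloxy)-4-oxo-4H-chromen-2-yl]-6-[(tert-butyldimethylsilyl)oxy]cyclohexa-2,5-dien-1-yl}-2-[4-(benzyloxy)-3-methoxyphenyl]-4H-chromen-4-one | COc1cc(-c2cc(=O)c3c(OCc4ccccc4)cc(OCc4ccccc4)c(C4C=C(-c5cc(=O)c6c(OCc7ccccc7)cc(OCc7ccccc7)cc6o5)CC=C4O[Si](C)(C)C(C)(C)C)c3o2)ccc1OCc1ccccc1 | intermediate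
22 | 5,7-bis(benzyloxy)-8-{5-[5,7-bis(benzyloxy)-4-oxo-4H-chromen-2-yl]-2-[(tert-butyldimethylsilyl)oxy]phenyl}-2-[4-(benzyloxy)-3-methoxyphenyl]-4H-chromen-4-one | COc1cc(-c2cc(=O)c3c(OCc4ccccc4)cc(OCc4ccccc4)c(-c4cc(-c5cc(=O)c6c(OCc7ccccc7)cc(OCc7ccccc7)cc6o5)ccc4O[Si](C)(C)C(C)(C)C)c3o2)ccc1OCc1ccccc1 | intermediate
23 | 5,7-bis(benzyloxy)-8-{5-[5,7-bis(benzyloxy)-4-oxo-4H-chromen-2-yl]-2-hydroxyphenyl}-2-[4-(benzyloxy)-3-methoxyphenyl]-4H-chromen-4-one | COc1cc(-c2cc(=O)c3c(OCc4ccccc4)cc(OCc4ccccc4)c(-c4cc(-c5cc(=O)c6c(OCc7ccccc7)cc(OCc7ccccc7)cc6o5)ccc4O)c3o2)ccc1OCc1ccccc1 | intermediate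
24 | 8-[5-(5,7-dihydroxy-4-oxo-4H-chromen-2-yl)-2-hydroxyphenyl]-5,7-dihydroxy-2-(4-hydroxy-3-methoxyphenyl)-4H-chromen-4-one | COc1cc(-c2cc(=O)c3c(O)cc(O)c(-c4cc(-c5cc(=O)c6c(O)cc(O)cc6o5)ccc4O)c3o2)ccc1O | target

Total step count: 13. Longest linear sequence: 11 steps (steps 1 to 8, then 11 to 13); the alkyne branch (steps 9 and 10) leaves the main line at compound 2.

Steps most likely to fail

Step 11. The cycloaddition may stall, because the alkyne is activated only vinylogously and the reacting diene terminus carries a di-ortho-substituted aryl group, so the silyl dienol ether may decay on prolonged heating. The addition may also leak to the regioisomer in which C3' bonds to the internal alkyne carbon. The fallback gives up the cycloaddition and makes the C8–C3' bond by Suzuki–Miyaura coupling. It sets out from 2 and 7.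
- Acylation of the lithium dianion of 2 with 7 (as in step 4) would give 1-[2,4-bis(benzyloxy)-6-hydroxyphenyl]-3-[4-(benzyloxy)-3-methoxyphenyl]propane-1,3-dione F1, which TsOH in toluene closes to 5,7-bis(benzyloxy)-2-[4-(benzyloxy)-3-methoxyphenyl]-4H-chromen-4-one F2.
- N-Iodosuccinimide with catalytic CF3CO2H in MeCN should iodinate C8, the position favoured in 5,7-dialkoxyflavones, to give 5,7-bis(benzyloxy)-2-[4-(benzyloxy)-3-methoxyphenyl]-8-iodo-4H-chromen-4-one F3.
- Purchased 4-(benzyloxy)-3-bromobenzoic acid is converted with (COCl)2 into 4-(benzyloxy)-3-bromobenzoyl chloride F4. With the dianion of 2 it would give 1-[2,4-bis(benzyloxy)-6-hydroxyphenyl]-3-[4-(benzyloxy)-3-bromophenyl]propane-1,3-dione F5 and, after cyclodehydration, 5,7-bis(benzyloxy)-2-[4-(benzyloxy)-3-bromophenyl]-4H-chromen-4-one F6.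
- Miyaura borylation (B2pin2, PdCl2(dppf), KOAc, dioxane, 90 °C) turns F6 into 5,7-bis(benzyloxy)-2-[4-(benzyloxy)-3-(4,4,5,5-tetramethyl-1,3,2-dioxaborolan-2-yl)phenyl]-4H-chromen-4-one F7.
- Coupling of F3 with F7 (Pd(PPh3)4, K3PO4, DMF/H2O, 90 °C) should give the hexabenzyl ether 5,7-bis(benzyloxy)-8-{2-(benzyloxy)-5-[5,7-bis(benzyloxy)-4-oxo-4H-chromen-2-yl]phenyl}-2-[4-(benzyloxy)-3-methoxyphenyl]-4H-chromen-4-one F8.
- Hydrogenolysis under the conditions of step 13 comes back to the route at 24.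

Step 10. Under the basic methanolic conditions methoxide may add to the newly formed conjugated terminal alkyne, or the pyranone ring may be opened by attack at C2. The fallback avoids alkoxide and sets out from 18.
- Ramirez olefination (CBr4, PPh3, CH2Cl2, 0 °C) would give 5,7-bis(benzyloxy)-2-(2,2-dibromovinyl)-4H-chromen-4-one F9.
- Palladium-catalysed hydrogenolysis of the bromine trans to the ring (Bu3SnH, Pd(PPh3)4, toluene, rt) would give 5,7-bis(benzyloxy)-2-[(Z)-2-bromovinyl]-4H-chromen-4-one F10.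
- Anti-elimination of HBr with DBU in toluene comes back to the route at 20.

Step 6. The vinyl organometallic may deprotonate the arylacetaldehyde instead of adding to it, or attack the chromone carbonyl. The fallback uses no basic organometallic and bypasses 12; it sets out from 10.
- Pinnick oxidation (NaClO2, NaH2PO4, 2-methylbut-2-ene, t-BuOH/H2O) would give {5,7-bis(benzyloxy)-2-[4-(benzyloxy)-3-methoxyphenyl]-4-oxo-4H-chromen-8-yl}acetic acid F11.
- (COCl)2 with catalytic DMF in CH2Cl2 converts it into {5,7-bis(benzyloxy)-2-[4-(benzyloxy)-3-methoxyphenyl]-4-oxo-4H-chromen-8-yl}acetyl chloride F12.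
- Stille acylation with tributyl(vinyl)stannane (PdCl(CH2Ph)(PPh3)2 cat., THF, 50 °C) gives the vinyl ketone and comes back to the route at 13.

Further compounds
F1 | step 11 | 1-[2,4-bis(benzyloxy)-6-hydroxyphenyl]-3-[4-(benzyloxy)-3-methoxyphenyl]propane-1,3-dione | COc1cc(C(=O)CC(=O)c2c(O)cc(OCc3ccccc3)cc2OCc2ccccc2)ccc1OCc1ccccc1
F2 | step 11 | 5,7-bis(benzyloxy)-2-[4-(benzyloxy)-3-methoxyphenyl]-4H-chromen-4-one | COc1cc(-c2cc(=O)c3c(OCc4ccccc4)cc(OCc4ccccc4)cc3o2)ccc1OCc1ccccc1
F3 | step 11 | 5,7-bis(benzyloxy)-2-[4-(benzyloxy)-3-methoxyphenyl]-8-iodo-4H-chromen-4-one | COc1cc(-c2cc(=O)c3c(OCc4ccccc4)cc(OCc4ccccc4)c(I)c3o2)ccc1OCc1ccccc1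
F4 | step 11 | 4-(benzyloxy)-3-bromobenzoyl chloride | O=C(Cl)c1ccc(OCc2ccccc2)c(Br)c1
F5 | step 11 | 1-[2,4-bis(benzyloxy)-6-hydroxyphenyl]-3-[4-(benzyloxy)-3-bromophenyl]propane-1,3-dione | O=C(CC(=O)c1c(O)cc(OCc2ccccc2)cc1OCc1ccccc1)c1ccc(OCc2ccccc2)c(Br)c1
F6 | step 11 | 5,7-bis(benzyloxy)-2-[4-(benzyloxy)-3-bromophenyl]-4H-chromen-4-one | O=c1cc(-c2ccc(OCc3ccccc3)c(Br)c2)oc2cc(OCc3ccccc3)cc(OCc3ccccc3)c12
F7 | step 11 | 5,7-bis(benzyloxy)-2-[4-(benzyloxy)-3-(4,4,5,5-tetramethyl-1,3,2-dioxaborolan-2-yl)phenyl]-4H-chromen-4-one | CC1(C)OB(c2cc(-c3cc(=O)c4c(OCc5ccccc5)cc(OCc5ccccc5)cc4o3)ccc2OCc2ccccc2)OC1(C)C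
F8 | step 11 | 5,7-bis(benzyloxy)-8-{2-(benzyloxy)-5-[5,7-bis(benzyloxy)-4-oxo-4H-chromen-2-yl]phenyl}-2-[4-(benzyloxy)-3-methoxyphenyl]-4H-chromen-4-one | COc1cc(-c2cc(=O)c3c(OCc4ccccc4)cc(OCc4ccccc4)c(-c4cc(-c5cc(=O)c6c(OCc7ccccc7)cc(OCc7ccccc7)cc6o5)ccc4OCc4ccccc4)c3o2)ccc1OCc1ccccc1
F9 | step 10 | 5,7-bis(benzyloxy)-2-(2,2-dibromovinyl)-4H-chromen-4-one | BrC(Br)=Cc1cc(=O)c2c(OCc3ccccc3)cc(OCc3ccccc3)cc2o1
F10 | step 10 | 5,7-bis(benzyloxy)-2-[(Z)-2-bromovinyl]-4H-chromen-4-one | Br/C=C\c1cc(=O)c2c(OCc3ccccc3)cc(OCc3ccccc3)cc2o1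
F11 | step 6 | {5,7-bis(benzyloxy)-2-[4-(benzyloxy)-3-methoxyphenyl]-4-oxo-4H-chromen-8-yl}acetic acid | COc1cc(-c2cc(=O)c3c(OCc4ccccc4)cc(OCc4ccccc4)c(CC(=O)O)c3o2)ccc1OCc1ccccc1
F12 | step 6 | {5,7-bis(benzyloxy)-2-[4-(benzyloxy)-3-methoxyphenyl]-4-oxo-4H-chromen-8-yl}acetyl chloride | COc1cc(-c2cc(=O)c3c(OCc4ccccc4)cc(OCc4ccccc4)c(CC(=O)Cl)c3o2)ccc1OCc1ccccc1
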